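Ring B is disconnected across C2'–C3' and C4'–C5' into a 2-pyranone and a two-carbon ketene acetal. The run C1' (ether oxygen), C6' (carboxyl), C5' (methyl) of ring B is the C4–C5–C6 edge of a 4-aryloxy-6-methyl-2-pyranone-5-carboxylate, and the adjacent C3' oxygen/C4' chlorine pair is chloroketene dimethyl acetal. One inverse-electron-demand cycloaddition, with loss of CO2 and methanol, therefore delivers the penta-substituted ring B with the diaryl ether already in place. The precursor is the pyranone carrying bis-benzylated ring A as its 4-aryloxy group, assembled by addition–elimination of the ring A phenol on a 4-chloropyranone. Formylation of the one free position (C2') and global dealkylation finish the synthesis.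

Key step: step 8

Remark (numbering): ring A is C1 (CO2Me), C2 (Me), C3 (O-aryl), C4 (OH), C5 (Me), C6 (OH); ring B is C1' (O-aryl), C2' (CHO), C3' (OH), C4' (Cl), C5' (Me), C6' (CO2H). ArO stands for 2,4-bis(benzyloxy)-5-(methoxycarbonyl)-3,6-dimethylphenoxy, which is protected ring A bound through its C3 oxygen.

Remark (stereochemistry): the target has no stereocentre, so nothing has to be set. The stereocentres of the two transient key-step intermediates are lost on aromatisation.

Remark (atom map, rechecked): pyranone C4, C5, C6 become C1', C6', C5'; pyranone C3 becomes C2'; the acetal carbon becomes C3' and the chlorinated carbon C4'.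

Remark (design): the leaving group on the pyranone is chloride, not a sulfonate, so that the hindered ring A phenoxide has only carbon to attack. All three benzyl groups and the C3' methyl ether are chosen to fall in one Lewis acid step.

Step 1
Reactants: 1 methyl 2,4-dihydroxy-3,6-dimethylbenzoate (methyl beta-orsellinate)
Product: 2 methyl 3-formyl-4,6-dihydroxy-2,5-dimethylbenzoate
Conditions: Cl2CHOMe, TiCl4, CH2Cl2, 0 °C to rt; then aq. HCl
Reagents that add atoms: dichloromethyl methyl ether, COC(Cl)Cl; water, O
Why: Rieche formylation (Friedel–Crafts type) at the only unsubstituted ring carbon, which is ortho to one hydroxyl and para to the other, with hydrolysis of the alpha-chloro ether to the aldehyde on work-up.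

Step 2
Reactants: 2 methyl 3-formyl-4,6-dihydroxy-2,5-dimethylbenzoate
Product: 3 methyl 4,6-bis(benzyloxy)-3-formyl-2,5-dimethylbenzoate
Conditions: BnBr, K2CO3, DMF, 60 °C
Reagents that add atoms: benzyl bromide, BrCc1ccccc1
Why: Williamson ether synthesis, in which the two carbonyl-chelated phenols need DMF and warming while K2CO3 leaves the methyl ester and the non-enolisable aldehyde alone.

Step 3
Reactants: 3 methyl 4,6-bis(benzyloxy)-3-formyl-2,5-dimethylbenzoate
Product: 5 methyl 4,6-bis(benzyloxy)-3-hydroxy-2,5-dimethylbenzoate, via aryl formate 4 (not isolated)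
Conditions: mCPBA, CH2Cl2, 0 °C to rt; then Et3N, MeOH, rt
Reagents that add atoms: 3-chloroperoxybenzoic acid, O=C(OO)c1cccc(Cl)c1
Why: Baeyer–Villiger oxidation of an electron-rich benzaldehyde (Dakin-type), in which the aryl group activated by ortho and para benzyloxy groups migrates to give formate 4, which amine-catalysed methanolysis cleaves without touching the hindered methyl benzoate.

Step 4
Reactants: 6 benzyl acetoacetate (benzyl 3-oxobutanoate); 7 malonyl dichloride
Product: 8 benzyl 4-hydroxy-6-methyl-2-oxo-2H-pyran-5-carboxylate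
Conditions: CH2Cl2, rt to 40 °C, N2 sweep to remove HCl
Reagents that add atoms: none
Why: Acylative pyranone annulation of a beta-keto ester with malonyl dichloride, by C-acylation of the enol at the central carbon and lactonisation of the ketone enol oxygen onto the second acid chloride, giving the 4-hydroxy tautomer.

Step 5
Reactants: 8 benzyl 4-hydroxy-6-methyl-2-oxo-2H-pyran-5-carboxylate
Product: 9 benzyl 4-chloro-6-methyl-2-oxo-2H-pyran-5-carboxylate
Conditions: POCl3, Et3N, MeCN, 70 °C
Reagents that add atoms: phosphoryl chloride, O=P(Cl)(Cl)Cl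
Why: Deoxychlorination of a vinylogous acid, in which the 4-hydroxyl is phosphorylated and chloride displaces dichlorophosphate by addition–elimination at C4, as in the standard preparation of 4-chloro-2-pyranones and 4-chlorocoumarins.

Step 6
Reactants: 5 methyl 4,6-bis(benzyloxy)-3-hydroxy-2,5-dimethylbenzoate; 9 benzyl 4-chloro-6-methyl-2-oxo-2H-pyran-5-carboxylate
Product: 10 benzyl 4-(ArO)-6-methyl-2-oxo-2H-pyran-5-carboxylate
Conditions: K2CO3, MeCN, rt to 50 °C
Reagents that add atoms: none
Why: Addition–elimination (vinylogous acyl substitution, SNAr-like), in which the phenoxide of 5 adds to C4 of 9, beta to the lactone carbonyl and next to the ester, and chloride leaves.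

Step 7
Reactants: 11 2-chloro-1,1,1-trimethoxyethane
Product: 12 2-chloro-1,1-dimethoxyethene (chloroketene dimethyl acetal)
Conditions: TMSOTf, i-Pr2NEt, CH2Cl2, 0 °C to rt; distil
Reagents that add atoms: none
Why: Dealcoholation of an orthoester to a ketene acetal, in which TMSOTf ionises 11 to a dimethoxycarbenium ion whose chlorine-acidified alpha hydrogen is removed by the hindered amine, the same manifold that turns acetals into enol ethers.

Step 8
Reactants: 10 benzyl 4-(ArO)-6-methyl-2-oxo-2H-pyran-5-carboxylate; 12 2-chloro-1,1-dimethoxyethene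
Product: 15 benzyl 2-(ArO)-5-chloro-4-methoxy-6-methylbenzoate, via bicyclic lactone 13 (not isolated), via dimethoxycyclohexadiene 14 (not isolated)
Conditions: 12 (5 equiv, added in portions), PhMe, 130 °C, sealed tube
Reagents that add atoms: none
Why: The chlorine-bearing carbon of 12, the nucleophilic end of the ketene acetal, adds to C6 of pyranone 10 (vinylogous to the lactone carbonyl and beta to the 5-ester) and the resulting dimethoxycarbenium carbon bonds to C3, so that the C4'–C5' and C2'–C3' bonds form in an asynchronous or stepwise polar (4+2) event giving the 2-oxabicyclo[2.2.2]octenone 13. Cycloreversion expels CO2 to give cyclohexadiene 14, and 1,2-loss of methanol (methoxy from the acetal carbon, hydrogen from the CHCl carbon) aromatises it to 15; since the only hydrogen on an sp3 ring carbon sits on the chlorinated carbon itself, hydrogen chloride cannot be eliminated and the chlorine is kept. The closest known reaction type is the inverse-electron-demand Diels–Alder reaction of 2-pyranone-5-carboxylates (coumalates) with ketene acetals and enol ethers, which gives alkoxybenzoates after loss of CO2 and alcohol. Ring B is closed by intermolecular (4+2) cycloaddition across C3 and C6 of the pyranone; the stereocentres of 13 and 14 form as mixtures and are all erased, so no stereocontrol is needed. The selectivity required is regiochemical (methoxy carbon next to C2', chlorine next to the C5' methyl) and is secured by matched polarisation: the ester and lactone carbonyl make C6 the acceptor terminus, while the 4-aryloxy donor makes C3 the electron-rich terminus that captures the oxocarbenium carbon.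

Step 9
Reactants: 15 benzyl 2-(ArO)-5-chloro-4-methoxy-6-methylbenzoate
Product: 16 benzyl 2-(ArO)-5-chloro-3-formyl-4-methoxy-6-methylbenzoate
Conditions: Cl2CHOMe, TiCl4, CH2Cl2, −78 to −20 °C; then H2O
Reagents that add atoms: dichloromethyl methyl ether, COC(Cl)Cl; water, O
Why: Rieche formylation at C2', the only hydrogen on an activated ring (ortho to the aryloxy and methoxy oxygens, para to the C5' methyl), with TiCl4 held between the two oxygens guiding the electrophile and low temperature limiting attack on the benzyl groups.

Step 10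
Reactants: 16 benzyl 2-(ArO)-5-chloro-3-formyl-4-methoxy-6-methylbenzoate
Product: 17 5-chloro-2-[2,4-dihydroxy-5-(methoxycarbonyl)-3,6-dimethylphenoxy]-3-formyl-4-hydroxy-6-methylbenzoic acid (target)
Conditions: BCl3, C6HMe5, CH2Cl2, −78 to 0 °C; then H2O
Reagents that add atoms: none
Why: Lewis acid dealkylation, in which BCl3 cleaves the two benzyl ethers and the benzyl ester through benzyl cations trapped by pentamethylbenzene and removes the C3' methyl ether by chelation with the ortho formyl group, while the methyl ester and the diaryl ether should survive at or below 0 °C.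

Compound list
1 | methyl 2,4-dihydroxy-3,6-dimethylbenzoate (methyl beta-orsellinate) | COC(=O)c1c(C)cc(O)c(C)c1O | starting material
2 | methyl 3-formyl-4,6-dihydroxy-2,5-dimethylbenzoate | COC(=O)c1c(C)c(C=O)c(O)c(C)c1O | intermediate
3 | methyl 4,6-bis(benzyloxy)-3-formyl-2,5-dimethylbenzoate | COC(=O)c1c(C)c(C=O)c(OCc2ccccc2)c(C)c1OCc1ccccc1 | intermediate
4 | methyl 4,6-bis(benzyloxy)-3-(formyloxy)-2,5-dimethylbenzoate | COC(=O)c1c(C)c(OC=O)c(OCc2ccccc2)c(C)c1OCc1ccccc1 | intermediate
5 | methyl 4,6-bis(benzyloxy)-3-hydroxy-2,5-dimethylbenzoate | COC(=O)c1c(C)c(O)c(OCc2ccccc2)c(C)c1OCc1ccccc1 | intermediate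
6 | benzyl acetoacetate (benzyl 3-oxobutanoate) | CC(=O)CC(=O)OCc1ccccc1 | starting material
7 | malonyl dichloride | O=C(Cl)CC(Cl)=O | starting material
8 | benzyl 4-hydroxy-6-methyl-2-oxo-2H-pyran-5-carboxylate | O=C1C=C(O)C(C(=O)OCc2ccccc2)=C(C)O1 | intermediate
9 | benzyl 4-chloro-6-methyl-2-oxo-2H-pyran-5-carboxylate | O=C1C=C(Cl)C(C(=O)OCc2ccccc2)=C(C)O1 | intermediate
10 | benzyl 4-[2,4-bis(benzyloxy)-5-(methoxycarbonyl)-3,6-dimethylphenoxy]-6-methyl-2-oxo-2H-pyran-5-carboxylate | O=C1C=C(Oc2c(C)c(C(=O)OC)c(OCc3ccccc3)c(C)c2OCc2ccccc2)C(C(=O)OCc2ccccc2)=C(C)O1 | intermediate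
11 | 2-chloro-1,1,1-trimethoxyethane | COC(CCl)(OC)OC | starting material
12 | 2-chloro-1,1-dimethoxyethene (chloroketene dimethyl acetal) | COC(OC)=CCl | intermediate
13 | benzyl 5-[2,4-bis(benzyloxy)-5-(methoxycarbonyl)-3,6-dimethylphenoxy]-7-chloro-8,8-dimethoxy-1-methyl-3-oxo-2-oxabicyclo[2.2.2]oct-5-ene-6-carboxylate (mixture of racemic diastereomers) | O=C1OC2(C)C(Cl)C(OC)(OC)C1C(Oc1c(C)c(C(=O)OC)c(OCc3ccccc3)c(C)c1OCc1ccccc1)=C2C(=O)OCc1ccccc1 | intermediate
14 | benzyl 6-[2,4-bis(benzyloxy)-5-(methoxycarbonyl)-3,6-dimethylphenoxy]-3-chloro-4,4-dimethoxy-2-methylcyclohexa-1,5-diene-1-carboxylate (racemic) | COC1(OC)C=C(Oc2c(C)c(C(=O)OC)c(OCc3ccccc3)c(C)c2OCc2ccccc2)C(C(=O)OCc2ccccc2)=C(C)C1Cl | intermediate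
15 | benzyl 2-[2,4-bis(benzyloxy)-5-(methoxycarbonyl)-3,6-dimethylphenoxy]-5-chloro-4-methoxy-6-methylbenzoate | COc1c(Cl)c(C)c(C(=O)OCc2ccccc2)c(Oc2c(C)c(C(=O)OC)c(OCc3ccccc3)c(C)c2OCc2ccccc2)c1 | intermediate
16 | benzyl 2-[2,4-bis(benzyloxy)-5-(methoxycarbonyl)-3,6-dimethylphenoxy]-5-chloro-3-formyl-4-methoxy-6-methylbenzoate | COc1c(Cl)c(C)c(C(=O)OCc2ccccc2)c(Oc2c(C)c(C(=O)OC)c(OCc3ccccc3)c(C)c2OCc2ccccc2)c1C=O | intermediate
17 | 5-chloro-2-[2,4-dihydroxy-5-(methoxycarbonyl)-3,6-dimethylphenoxy]-3-formyl-4-hydroxy-6-methylbenzoic acid | COC(=O)c1c(C)c(Oc2c(C=O)c(O)c(Cl)c(C)c2C(=O)O)c(O)c(C)c1O | target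

Total step count: 10 steps.
Longest linear sequence: 7 steps (steps 1, 2, 3, 6, 8, 9, 10; compounds 1, 2, 3, 5, 10, 15, 16, 17).

Steps most likely to fail

Step 8. The cycloaddition may stall, because the 4-aryloxy donor makes the diene less electron-poor, C6 carries a methyl group, and the chlorinated ketene acetal is less nucleophilic and bulkier than the parent. The ketene acetal may also oligomerise first, or the methanol released may exchange with the aryloxy group at C4 of unreacted pyranone. The fallback sets out from 10 and uses the unsubstituted partner 1,1-dimethoxyethene (C=C(OC)OC) in toluene at 110 °C, the established version of this pyranone-to-anisole conversion. It should pass through the bicyclic lactone benzyl 5-(ArO)-8,8-dimethoxy-1-methyl-3-oxo-2-oxabicyclo[2.2.2]oct-5-ene-6-carboxylate F1 and the diene benzyl 6-(ArO)-4,4-dimethoxy-2-methylcyclohexa-1,5-diene-1-carboxylate F2 to the chlorine-free arene benzyl 2-(ArO)-4-methoxy-6-methylbenzoate F3. Electrophilic chlorination of that arene with N-chlorosuccinimide in MeCN should then go at C4' (ortho to methoxy, para to the aryloxy oxygen), since C2' is shielded by the bulky aryloxy group. The route is rejoined at 15.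

Step 9. Attack at the crowded C2' may be slow, while TiCl4 strips benzyl groups (helped by chelation at the ring A benzyl ether next to the methyl ester) or the C3' methyl ether, giving mixtures of partly deprotected material. The fallback sets out from 15 and avoids the strong Lewis acid. Iodination with N-iodosuccinimide and catalytic CF3CO2H in MeCN should give benzyl 2-(ArO)-5-chloro-3-iodo-4-methoxy-6-methylbenzoate F4. Iodine–magnesium exchange with i-PrMgCl·LiCl in THF at −40 °C, which the two doubly ortho-substituted esters should tolerate, followed by a DMF quench, should give the aldehyde. The route is rejoined at 16.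

Step 10. Cleavage of the hindered benzyl ester or of the methyl ether may be incomplete. Benzyl cations may alkylate the electron-rich rings if trapping is slow. Longer exposure may start to cleave the methyl ester or acylate the ring A C4 hydroxyl with the ring B carboxyl (seven-membered lactone closure). The fallback sets out from 16 and separates the two tasks. Hydrogenolysis (H2 at 1 atm, Pd/C (palladium on carbon), EtOAc, rt, stopped after three equivalents) should remove the three benzyl groups under neutral conditions; the hindered aldehyde and the electron-rich aryl chloride are expected to react more slowly. This should give 5-chloro-2-[2,4-dihydroxy-5-(methoxycarbonyl)-3,6-dimethylphenoxy]-3-formyl-4-methoxy-6-methylbenzoic acid F5. BCl3 in CH2Cl2 at −78 to 0 °C is then needed only for the chelation-controlled removal of the methyl ether ortho to the formyl group. The route is rejoined at 17.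

Further compounds
F1 | step 8 | benzyl 5-[2,4-bis(benzyloxy)-5-(methoxycarbonyl)-3,6-dimethylphenoxy]-8,8-dimethoxy-1-methyl-3-oxo-2-oxabicyclo[2.2.2]oct-5-ene-6-carboxylate (racemic) | O=C1OC2(C)CC(OC)(OC)C1C(Oc1c(C)c(C(=O)OC)c(OCc3ccccc3)c(C)c1OCc1ccccc1)=C2C(=O)OCc1ccccc1
F2 | step 8 | benzyl 6-[2,4-bis(benzyloxy)-5-(methoxycarbonyl)-3,6-dimethylphenoxy]-4,4-dimethoxy-2-methylcyclohexa-1,5-diene-1-carboxylate | COC1(OC)C=C(Oc2c(C)c(C(=O)OC)c(OCc3ccccc3)c(C)c2OCc2ccccc2)C(C(=O)OCc2ccccc2)=C(C)C1
F3 | step 8 | benzyl 2-[2,4-bis(benzyloxy)-5-(methoxycarbonyl)-3,6-dimethylphenoxy]-4-methoxy-6-methylbenzoate | COc1cc(C)c(C(=O)OCc2ccccc2)c(Oc2c(C)c(C(=O)OC)c(OCc3ccccc3)c(C)c2OCc2ccccc2)c1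
F4 | step 9 | benzyl 2-[2,4-bis(benzyloxy)-5-(methoxycarbonyl)-3,6-dimethylphenoxy]-5-chloro-3-iodo-4-methoxy-6-methylbenzoate | COc1c(Cl)c(C)c(C(=O)OCc2ccccc2)c(Oc2c(C)c(C(=O)OC)c(OCc3ccccc3)c(C)c2OCc2ccccc2)c1I
F5 | step 10 | 5-chloro-2-[2,4-dihydroxy-5-(methoxycarbonyl)-3,6-dimethylphenoxy]-3-formyl-4-methoxy-6-methylbenzoic acid | COC(=O)c1c(C)c(Oc2c(C=O)c(OC)c(Cl)c(C)c2C(=O)O)c(O)c(C)c1O
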